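**Retrosynthetic overview**
- The target is made from its symmetric ring-B resorcinol (the 3,5-dihydroxy tetraphenol) by forming one aryl C–OMe bond: a desymmetrising dehydrative mono-etherification with methanol, used as the last step.
- The tetraphenol comes from a tetra-O-benzyl stilbene by one global hydrogenation (C=C plus four O-benzyl groups).
- The stilbene comes from a 2,6-dibromostilbene by a double Negishi benzylation with 4-(benzyloxy)benzylzinc chloride.
- The dibromostilbene comes from Horner–Wadsworth–Emmons olefination of 3,5-bis(benzyloxy)-2,6-dibromobenzaldehyde, itself made by NBS dibromination of 3,5-bis(benzyloxy)benzaldehyde.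
- No ring is formed: all four benzene rings are bought. Order of attachment: ring B, then ring A, then the two hydroxybenzyl rings.

Assumption: the target has no stereocentre, stereogenic axis or double bond, so it is achiral and needs no stereocontrol; the E-alkene of the intermediates is removed by hydrogenation.

**Route**

Step 1
Reactants: 1 3,5-bis(benzyloxy)benzaldehyde
Product: 2 3,5-bis(benzyloxy)-2,6-dibromobenzaldehyde
Conditions: NBS (2.3 equiv), MeCN, 0 °C → 45 °C, dark
Reagents that add atoms: N-bromosuccinimide (NBS), O=C1CCC(=O)N1Br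
Why: Electrophilic aromatic bromination puts each bromine para to one benzyloxy group and ortho to the other (C-2 and C-6), while C-4 is shielded between the two benzyloxy groups, as in the known 2,6-dibromination of 3,5-dimethoxybenzaldehyde and 3,5-dimethoxytoluene.

Step 2
Reactants: 2 3,5-bis(benzyloxy)-2,6-dibromobenzaldehyde; 3 diethyl (3-methoxybenzyl)phosphonate
Product: 5 (E)-1,5-bis(benzyloxy)-2,4-dibromo-3-[2-(3-methoxyphenyl)ethenyl]benzene, via phosphonate carbanion potassium salt 4 (not isolated)
Conditions: 3, KOtBu (1.2 equiv), THF, 0 °C; then 2, 0 °C → rt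
Reagents that add atoms: none
Why: Horner–Wadsworth–Emmons olefination of a non-enolisable aldehyde with a benzylic phosphonate anion gives the E-stilbene under thermodynamic control, and the alkene geometry is irrelevant because it is hydrogenated in step 4.

Step 3
Reactants: 5 (E)-1,5-bis(benzyloxy)-2,4-dibromo-3-[2-(3-methoxyphenyl)ethenyl]benzene; 6 4-(benzyloxy)benzyl chloride
Product: 8 (E)-1,5-bis(benzyloxy)-2,4-bis[4-(benzyloxy)benzyl]-3-[2-(3-methoxyphenyl)ethenyl]benzene, via benzylic zinc chloride 7 (not isolated)
Conditions: 6 (3.0 equiv), Zn dust, LiCl, THF, 25 °C; then 5, Pd(OAc)2 (4 mol%), SPhos (8 mol%), THF, 25 → 55 °C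
Reagents that add atoms: none
Why: LiCl-promoted zinc insertion into the benzylic chloride followed by a double Negishi sp2–sp3 coupling works on di-ortho-substituted electron-rich aryl bromides with a bulky biarylphosphine ligand, and it fixes both benzyl groups at the brominated positions with no regiochemical ambiguity.

Step 4
Reactants: 8 (E)-1,5-bis(benzyloxy)-2,4-bis[4-(benzyloxy)benzyl]-3-[2-(3-methoxyphenyl)ethenyl]benzene
Product: 9 2,6-bis(4-hydroxybenzyl)-3,5-dihydroxy-3′-methoxybibenzyl
Conditions: H2 (3 bar), 10% Pd/C, EtOAc–MeOH 1:1, rt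
Reagents that add atoms: none
Why: Catalytic hydrogenation reduces the stilbene C=C and hydrogenolyses all four benzyl ethers in one operation, while the diarylmethane C–C bonds and the aryl methyl ether are inert.

Step 5
Reactants: 9 2,6-bis(4-hydroxybenzyl)-3,5-dihydroxy-3′-methoxybibenzyl
Product: 10 2,6-bis(p-hydroxybenzyl)-3,5′-dimethoxy-3-hydroxybibenzyl (target)
Conditions: 3 M HCl in anhydrous MeOH (0.05 M in 9), 3 Å MS, 60 °C, Ar; stop at about 90% conversion
Reagents that add atoms: methanol, CO
Why: Proposed new method: acid-catalysed dehydrative mono-etherification of the symmetric resorcinol ring with methanol — C-protonation at the one free ring position (C-4, ortho/para to both hydroxyls, with the charge further stabilised by the three alkyl groups) gives the O-protonated 3-hydroxycyclohexa-2,4-dienone tautomer, methanol adds to its carbonyl carbon, water leaves and the ring re-aromatises with a new aryl C–OMe bond; either homotopic C–OH gives 10, the two p-hydroxybenzyl phenols and the anisole ring cannot reach such a keto form and stay untouched, and a second exchange is slower because each OH→OMe change lowers ring C-basicity by roughly one pK unit; closest known reaction type: HCl/MeOH etherification of phloroglucinol (to 5-methoxyresorcinol and 3,5-dimethoxyphenol) and H2SO4/MeOH etherification of 2-naphthol, not yet shown for a monocyclic resorcinol or as a desymmetrisation.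

**Compound list**
1 | 3,5-bis(benzyloxy)benzaldehyde | O=Cc1cc(OCc2ccccc2)cc(OCc2ccccc2)c1 | starting material
2 | 3,5-bis(benzyloxy)-2,6-dibromobenzaldehyde | O=Cc1c(Br)c(OCc2ccccc2)cc(OCc2ccccc2)c1Br | intermediate
3 | diethyl (3-methoxybenzyl)phosphonate | CCOP(=O)(Cc1cccc(OC)c1)OCC | starting material
4 | potassium salt of the diethyl (3-methoxybenzyl)phosphonate carbanion | CCOP(=O)(OCC)[CH-]c1cccc(OC)c1.[K+] | intermediate
5 | (E)-1,5-bis(benzyloxy)-2,4-dibromo-3-[2-(3-methoxyphenyl)ethenyl]benzene | COc1cccc(/C=C/c2c(Br)c(OCc3ccccc3)cc(OCc3ccccc3)c2Br)c1 | intermediate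
6 | 4-(benzyloxy)benzyl chloride | ClCc1ccc(OCc2ccccc2)cc1 | starting material
7 | [4-(benzyloxy)benzyl]zinc chloride | Cl[Zn]Cc1ccc(OCc2ccccc2)cc1 | intermediate
8 | (E)-1,5-bis(benzyloxy)-2,4-bis[4-(benzyloxy)benzyl]-3-[2-(3-methoxyphenyl)ethenyl]benzene | COc1cccc(/C=C/c2c(Cc3ccc(OCc4ccccc4)cc3)c(OCc3ccccc3)cc(OCc3ccccc3)c2Cc2ccc(OCc3ccccc3)cc2)c1 | intermediate
9 | 2,6-bis(4-hydroxybenzyl)-3,5-dihydroxy-3′-methoxybibenzyl | COc1cccc(CCc2c(Cc3ccc(O)cc3)c(O)cc(O)c2Cc2ccc(O)cc2)c1 | intermediate
10 | 2,6-bis(p-hydroxybenzyl)-3,5′-dimethoxy-3-hydroxybibenzyl | COc1cccc(CCc2c(Cc3ccc(O)cc3)c(O)cc(OC)c2Cc2ccc(O)cc2)c1 | target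

**Summary**
Total step count: 5. Longest linear sequence: 5 (1 → 2 → 5 → 8 → 9 → 10).

**Steps most likely to fail and fallbacks**

Step 5 (proposed new mono-etherification). The risks are that ring C-protonation is too slow at 60 °C, that over-etherification occurs, or that forcing conditions cause acid-induced loss or migration of a p-hydroxybenzyl group. The fallback uses known chemistry and desymmetrises earlier, where only two hydroxyls are free. It sets out from 5: BCl3 with pentamethylbenzene in CH2Cl2 at −78 °C removes the two benzyl ethers without touching the methyl ether and gives (E)-4,6-dibromo-5-[2-(3-methoxyphenyl)ethenyl]benzene-1,3-diol F1. Statistical mono-methylation (MeI 1.0 equiv, K2CO3, acetone, rt, diol recycled) gives (E)-2,4-dibromo-5-methoxy-3-[2-(3-methoxyphenyl)ethenyl]phenol F2. Double Negishi coupling with excess 7 (one extra equivalent is consumed by the free phenol; Pd(OAc)2/SPhos) gives (E)-2,4-bis[4-(benzyloxy)benzyl]-5-methoxy-3-[2-(3-methoxyphenyl)ethenyl]phenol F3. Hydrogenation (H2, Pd/C) of the alkene and the two benzyl ethers brings the sequence back to the route at 10.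

Step 3 (double Negishi coupling at two di-ortho-substituted positions). The risks are stalling at the mono-coupled bromide or protodebromination. The fallback replaces cross-coupling by carbonyl addition and sets out from 5. Bromine–lithium exchange with n-BuLi in THF at −78 °C and addition to commercial 4-(benzyloxy)benzaldehyde is run twice in the same flask (the second exchange on the lithium alkoxide). This gives {4,6-bis(benzyloxy)-2-[(E)-2-(3-methoxyphenyl)ethenyl]-1,3-phenylene}bis{[4-(benzyloxy)phenyl]methanol} F4 as a diastereomer mixture. Hydrogenation (H2, Pd/C, EtOAc–MeOH, cat. HCl) then hydrogenolyses both diarylmethanol C–O bonds together with the four benzyl ethers and reduces the alkene, coming back to the route at 9.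

Step 1 (2,6-dibromination of a deactivated aldehyde). The risks are a sluggish second bromination or some 2,4-dibromo isomer. The fallback brominates at the more reactive alcohol oxidation level and sets out from 1. NaBH4 in MeOH gives 3,5-bis(benzyloxy)benzyl alcohol F5. NBS (2.1 equiv) in MeCN at 0 °C gives [3,5-bis(benzyloxy)-2,6-dibromophenyl]methanol F6, following the well-established 2,6-dibromination of 3,5-dialkoxytoluene-type rings. MnO2 in CH2Cl2 oxidises F6 and the sequence comes back to the route at 2.

**Further compounds**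
F1 | step 5 | (E)-4,6-dibromo-5-[2-(3-methoxyphenyl)ethenyl]benzene-1,3-diol | COc1cccc(/C=C/c2c(Br)c(O)cc(O)c2Br)c1
F2 | step 5 | (E)-2,4-dibromo-5-methoxy-3-[2-(3-methoxyphenyl)ethenyl]phenol | COc1cccc(/C=C/c2c(Br)c(O)cc(OC)c2Br)c1
F3 | step 5 | (E)-2,4-bis[4-(benzyloxy)benzyl]-5-methoxy-3-[2-(3-methoxyphenyl)ethenyl]phenol | COc1cccc(/C=C/c2c(Cc3ccc(OCc4ccccc4)cc3)c(O)cc(OC)c2Cc2ccc(OCc3ccccc3)cc2)c1
F4 | step 3 | {4,6-bis(benzyloxy)-2-[(E)-2-(3-methoxyphenyl)ethenyl]-1,3-phenylene}bis{[4-(benzyloxy)phenyl]methanol} (diastereomer mixture) | COc1cccc(/C=C/c2c(C(O)c3ccc(OCc4ccccc4)cc3)c(OCc3ccccc3)cc(OCc3ccccc3)c2C(O)c2ccc(OCc3ccccc3)cc2)c1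
F5 | step 1 | 3,5-bis(benzyloxy)benzyl alcohol | OCc1cc(OCc2ccccc2)cc(OCc2ccccc2)c1
F6 | step 1 | [3,5-bis(benzyloxy)-2,6-dibromophenyl]methanol | OCc1c(Br)c(OCc2ccccc2)cc(OCc2ccccc2)c1Br
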